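**Retrosynthetic overview**
- The epoxide is added last, by site- and face-selective epoxidation of the 1(10)-alkene of a germacra-1(10),4,7(11)-trien-12,6-olide diacetate.
- Key step: the butenolide and the 13-acetate are made together from a ten-membered α-allenol by a palladium-catalysed oxidative carbonylative acetoxy-lactonisation, which forms the lactone C–O bond and the C13–OAc bond.
- The ten-membered ring (C6–C7 bond, C6 stereocentre) comes from a chromium-mediated propargyl-to-allenyl closure of an acyclic bromo enal.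
- The chain comes from a C5 enal acetal, allyl acetate, methyl methacrylate, 1-(trimethylsilyl)propyne and formaldehyde; C3 is set by iridium-catalysed allylation and the 1(10)E alkene by cross-metathesis.
- Ring order: ten-membered carbocycle, then butenolide, then epoxide.

Assumption: positions are given in germacrane numbering (ring C1–C10, lactone carbons C11–C13, methyls C14 and C15); the named antipode of a chiral ligand is the one taken to give the stated configuration, and the stated configuration defines the step.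

Step 1
Reactants: 1 (E)-4,4-dimethoxy-2-methylbut-2-enal; 2 allyl acetate
Product: 3 (2E,4S)-1,1-dimethoxy-3-methylhepta-2,6-dien-4-ol
Conditions: [Ir(cod)Cl]2 (2.5 mol %), (S)-BINAP (5 mol %), 4-chloro-3-nitrobenzoic acid (10 mol %), Cs2CO3 (20 mol %), i-PrOH (2 equiv), THF, 100 °C
Reagents that add atoms: allyl acetate, C=CCOC(C)=O
Why: Krische iridium-catalysed transfer-hydrogenative carbonyl allylation, in which the chiral allyliridium complex adds to the Si face of the enal and sets C3 as S, while the basic medium leaves the acetal intact.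

Step 2
Reactants: 3 (2E,4S)-1,1-dimethoxy-3-methylhepta-2,6-dien-4-ol; 4 methyl methacrylate
Product: 5 methyl (2E,5S,6E)-5-hydroxy-8,8-dimethoxy-2,6-dimethylocta-2,6-dienoate
Conditions: second-generation Hoveyda–Grubbs catalyst, RuCl2(H2IMes)(=CH-2-(i-PrO)C6H4) (5 mol %), methyl methacrylate (10 equiv), CH2Cl2, 40 °C
Reagents that add atoms: methyl methacrylate, C=C(C)C(=O)OC
Why: olefin cross-metathesis of a terminal alkene with a methacrylate gives the (E)-trisubstituted enoate (the future 1(10)E alkene) with high selectivity, and the hindered trisubstituted alkene does not react.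

Step 3
Reactants: 5 methyl (2E,5S,6E)-5-hydroxy-8,8-dimethoxy-2,6-dimethylocta-2,6-dienoate
Product: 6 (2E,5S,6E)-8,8-dimethoxy-2,6-dimethylocta-2,6-diene-1,5-diol
Conditions: i-Bu2AlH (3.5 equiv), CH2Cl2, −78 °C
Reagents that add atoms: none
Why: 1,2-reduction of the enoate to the allylic alcohol with i-Bu2AlH leaves the acetal, both alkenes and C3 untouched.

Step 4
Reactants: 6 (2E,5S,6E)-8,8-dimethoxy-2,6-dimethylocta-2,6-diene-1,5-diol
Product: 7 (2E,4S,6E)-8-bromo-1,1-dimethoxy-3,7-dimethylocta-2,6-dien-4-ol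
Conditions: CBr4, PPh3, CH2Cl2, −30 °C
Reagents that add atoms: carbon tetrabromide, BrC(Br)(Br)Br
Why: Appel bromination is much faster at the unhindered primary allylic hydroxyl than at the secondary one, and it does not change the alkene geometry.

Step 5
Reactants: 7 (2E,4S,6E)-8-bromo-1,1-dimethoxy-3,7-dimethylocta-2,6-dien-4-ol; 8 1-(trimethylsilyl)propyne
Product: 10 (2E,4S,6E)-1,1-dimethoxy-3,7-dimethylundeca-2,6-dien-10-yn-4-ol, via silylalkyne 9 (not isolated)
Conditions: 8 (2.5 equiv), n-BuLi (2.4 equiv), THF, −78 °C, then 7, −78 to −20 °C; then K2CO3, MeOH, rt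
Reagents that add atoms: 1-(trimethylsilyl)propyne, CC#C[Si](C)(C)C
Why: SN2 alkylation of lithiated 1-(trimethylsilyl)propyne at its propargylic carbon (Corey–Kirst propargylation) forms the C8–C9 bond, and methanolysis then removes the silyl group.

Step 6
Reactants: 10 (2E,4S,6E)-1,1-dimethoxy-3,7-dimethylundeca-2,6-dien-10-yn-4-ol
Product: 11 (6E,9S,10E)-12,12-dimethoxy-6,10-dimethyldodeca-6,10-dien-2-yne-1,9-diol
Conditions: n-BuLi (2.2 equiv), THF, −78 °C; (CH2O)n, −78 °C to rt; then aq. NH4Cl
Reagents that add atoms: formaldehyde (as paraformaldehyde), C=O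
Why: addition of the lithium acetylide (alkoxide dianion) to formaldehyde installs C13 as a propargylic alcohol.

Step 7
Reactants: 11 (6E,9S,10E)-12,12-dimethoxy-6,10-dimethyldodeca-6,10-dien-2-yne-1,9-diol
Product: 12 (2E,4S,6E)-12-bromo-1,1-dimethoxy-3,7-dimethyldodeca-2,6-dien-10-yn-4-ol
Conditions: CBr4, PPh3, CH2Cl2, −30 °C
Reagents that add atoms: carbon tetrabromide, BrC(Br)(Br)Br
Why: Appel bromination again selects the primary (propargylic) hydroxyl over the secondary allylic one.

Step 8
Reactants: 12 (2E,4S,6E)-12-bromo-1,1-dimethoxy-3,7-dimethyldodeca-2,6-dien-10-yn-4-ol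
Product: 14 (2E,4S,6E)-12-bromo-3,7-dimethyl-1-oxododeca-2,6-dien-10-yn-4-yl acetate, via acetal acetate 13 (not isolated)
Conditions: AcCl, 2,4,6-collidine, CH2Cl2, 0 °C; then 5% aq. oxalic acid, THF, rt
Reagents that add atoms: acetyl chloride, CC(Cl)=O; water, O
Why: O-acetylation with a hindered base that does not alkylate at the propargylic bromide, followed by mild hydrolysis of the enal dimethyl acetal, gives the (E)-enal with the C3 acetate in place.

Step 9
Reactants: 14 (2E,4S,6E)-12-bromo-3,7-dimethyl-1-oxododeca-2,6-dien-10-yn-4-yl acetate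
Product: 15 (1S,2E,4R,8E)-5-ethenylidene-4-hydroxy-2,8-dimethylcyclodeca-2,8-dien-1-yl acetate
Conditions: CrCl2 (10 equiv), THF, 0.002 M (slow addition of 14), rt
Reagents that add atoms: none
Why: intramolecular Nozaki–Hiyama reaction, in which divalent chromium gives a primary propargylchromium that adds through its γ-carbon (SE2′) to the enal, closing the ten-membered ring as the α-allenol; C6 (R) is set by macrocyclic control, through a chair–chair-like transition state with the C3 acetate and the forming C6–O bond pseudo-equatorial, as in chromium closures of germacranolide precursors.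

Step 10
Reactants: 15 (1S,2E,4R,8E)-5-ethenylidene-4-hydroxy-2,8-dimethylcyclodeca-2,8-dien-1-yl acetate
Product: 16 [(6E,9S,10E,11aR)-9-acetoxy-6,10-dimethyl-2-oxo-2,4,5,8,9,11a-hexahydrocyclodeca[b]furan-3-yl]methyl acetate
Conditions: Pd(OAc)2 (10 mol %), 1,4-benzoquinone (2 equiv), LiOAc (4 equiv), CO (1 atm), AcOH–THF (1:4), rt
Reagents that add atoms: carbon monoxide, [C-]#[O+]; acetic acid, CC(=O)O
Why: Proposed new method: the C6 hydroxyl, CO and divalent palladium give an alkoxycarbonyl–palladium species that adds across the distal allene π-bond in a 5-exo mode, placing the acyl carbon on the central allene carbon C11 and leaving a π-allylpalladium over C7–C11–C13, which acetate (activated by benzoquinone) opens at the unhindered terminus C13, so the lactone C–O bond, the C7=C11 alkene and the C13–OAc bond form in one operation with C6 untouched, and benzoquinone returns zerovalent palladium to the divalent state; the closest known reactions are the Ru3(CO)12-catalysed cyclocarbonylation of α-allenols to butenolides and Bäckvall-type palladium/benzoquinone acetoxylation of π-allyl intermediates.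

Step 11
Reactants: 16 [(6E,9S,10E,11aR)-9-acetoxy-6,10-dimethyl-2-oxo-2,4,5,8,9,11a-hexahydrocyclodeca[b]furan-3-yl]methyl acetate
Product: 17 (1R,3S,6R,10R)-3,13-diacetoxy-1,10-epoxygermacra-4E,7(11)-dien-12,6-olide (target)
Conditions: mCPBA (1.1 equiv), NaHCO3, CH2Cl2, 0 °C
Reagents that add atoms: 3-chloroperbenzoic acid, OOC(=O)c1cccc(Cl)c1
Why: Prilezhaev epoxidation attacks only the electron-rich 1(10)-alkene (the 4,5-alkene is deactivated by two allylic acyloxy groups and the butenolide alkene is electron-poor) from the outer face of the preferred crossed ring conformer, giving the trans (1R,10R) epoxide as in the epoxidation of costunolide; no base strong enough to epimerise C6 is used after step 10.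

**Compound list**
1 | (E)-4,4-dimethoxy-2-methylbut-2-enal | O=C/C(C)=C/C(OC)OC | starting material
2 | allyl acetate | C=CCOC(C)=O | starting material
3 | (2E,4S)-1,1-dimethoxy-3-methylhepta-2,6-dien-4-ol | COC(OC)/C=C(C)/[C@@H](O)CC=C | intermediate
4 | methyl methacrylate | C=C(C)C(=O)OC | starting material
5 | methyl (2E,5S,6E)-5-hydroxy-8,8-dimethoxy-2,6-dimethylocta-2,6-dienoate | COC(OC)/C=C(C)/[C@@H](O)C/C=C(\C)C(=O)OC | intermediate
6 | (2E,5S,6E)-8,8-dimethoxy-2,6-dimethylocta-2,6-diene-1,5-diol | COC(OC)/C=C(C)/[C@@H](O)C/C=C(\C)CO | intermediate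
7 | (2E,4S,6E)-8-bromo-1,1-dimethoxy-3,7-dimethylocta-2,6-dien-4-ol | COC(OC)/C=C(C)/[C@@H](O)C/C=C(\C)CBr | intermediate
8 | 1-(trimethylsilyl)propyne | CC#C[Si](C)(C)C | starting material
9 | (2E,4S,6E)-1,1-dimethoxy-3,7-dimethyl-11-(trimethylsilyl)undeca-2,6-dien-10-yn-4-ol | COC(OC)/C=C(C)/[C@@H](O)C/C=C(\C)CCC#C[Si](C)(C)C | intermediate (not isolated)
10 | (2E,4S,6E)-1,1-dimethoxy-3,7-dimethylundeca-2,6-dien-10-yn-4-ol | COC(OC)/C=C(C)/[C@@H](O)C/C=C(\C)CCC#C | intermediate
11 | (6E,9S,10E)-12,12-dimethoxy-6,10-dimethyldodeca-6,10-dien-2-yne-1,9-diol | COC(OC)/C=C(C)/[C@@H](O)C/C=C(\C)CCC#CCO | intermediate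
12 | (2E,4S,6E)-12-bromo-1,1-dimethoxy-3,7-dimethyldodeca-2,6-dien-10-yn-4-ol | COC(OC)/C=C(C)/[C@@H](O)C/C=C(\C)CCC#CCBr | intermediate
13 | (2E,4S,6E)-12-bromo-1,1-dimethoxy-3,7-dimethyldodeca-2,6-dien-10-yn-4-yl acetate | COC(OC)/C=C(C)/[C@@H](OC(C)=O)C/C=C(\C)CCC#CCBr | intermediate (not isolated)
14 | (2E,4S,6E)-12-bromo-3,7-dimethyl-1-oxododeca-2,6-dien-10-yn-4-yl acetate | O=C/C=C(C)/[C@@H](OC(C)=O)C/C=C(\C)CCC#CCBr | intermediate
15 | (1S,2E,4R,8E)-5-ethenylidene-4-hydroxy-2,8-dimethylcyclodeca-2,8-dien-1-yl acetate | C=C=C1CC/C(C)=C/C[C@H](OC(C)=O)/C(C)=C/[C@H]1O | intermediate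
16 | [(6E,9S,10E,11aR)-9-acetoxy-6,10-dimethyl-2-oxo-2,4,5,8,9,11a-hexahydrocyclodeca[b]furan-3-yl]methyl acetate | CC(=O)OCC1=C2CC/C(C)=C/C[C@H](OC(C)=O)/C(C)=C/[C@H]2OC1=O | intermediate
17 | (1R,3S,6R,10R)-3,13-diacetoxy-1,10-epoxygermacra-4E,7(11)-dien-12,6-olide | CC(=O)OCC1=C2CC[C@@]3(C)O[C@@H]3C[C@H](OC(C)=O)/C(C)=C/[C@H]2OC1=O | target

**Total step count:** 11. **Longest linear sequence:** 11.

**Steps most likely to fail**

Step 10 (the proposed new lactonisation). Direct 5-endo oxypalladation of the allenol to a 2,5-dihydrofuran, or acetate attack at C7, could compete. The fallback builds the butenolide by known vinyl iodide chemistry; it sets out from alkyne 10 and comes back at 16, bypassing steps 6 to 10. The dianion of 10 (n-BuLi) is carboxylated with CO2 and the acid methylated (MeI, K2CO3) to the ynoate methyl (6E,9S,10E)-9-hydroxy-12,12-dimethoxy-6,10-dimethyldodeca-6,10-dien-2-ynoate F1. A MgI2-mediated iodo-aldol reaction with formaldehyde (β-iodo Morita–Baylis–Hillman type) gives the iodo enoate methyl (2Z,6E,9S,10E)-9-hydroxy-2-(hydroxymethyl)-3-iodo-12,12-dimethoxy-6,10-dimethyldodeca-2,6,10-trienoate F2. Aqueous oxalic acid frees the enal methyl (2Z,6E,9S,10E)-9-hydroxy-2-(hydroxymethyl)-3-iodo-6,10-dimethyl-12-oxododeca-2,6,10-trienoate F3. Nozaki–Hiyama–Kishi ring closure (CrCl2, NiCl2 2 mol %, high dilution), with lactonisation of the chromium alkoxide onto the cis ester, gives the diol lactone (6E,9S,10E,11aR)-9-hydroxy-3-(hydroxymethyl)-6,10-dimethyl-4,5,8,9-tetrahydrocyclodeca[b]furan-2(11aH)-one F4. Acetylation of both hydroxyls (Ac2O, pyridine, DMAP) gives 16.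

Step 9 (chromium ring closure). The most likely failure is low or opposite selectivity at C6. The fallback sets out from 14 and comes back at 15. It accepts the ring-closure product as the C6 epimer (1S,2E,4S,8E)-5-ethenylidene-4-hydroxy-2,8-dimethylcyclodeca-2,8-dien-1-yl acetate F5 and sets C6 by an invertive C–O substitution instead of by the C–C bond-forming event. A Mitsunobu reaction with chloroacetic acid (PPh3, DIAD) gives the inverted ester (1S,2E,4R,8E)-4-(2-chloroacetoxy)-5-ethenylidene-2,8-dimethylcyclodeca-2,8-dien-1-yl acetate F6, and thiourea with NaHCO3 removes the chloroacetate without touching the acetate to give 15. If the ring does not close at all, or closes through C13 to the twelve-membered homopropargylic alcohol, the fallback for step 10 is used, since it bypasses this step.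

Step 11 (epoxidation). The peracid could attack the other face of the 1(10)-alkene if the ring conformer preference differs from that of costunolide. The fallback sets out from 16 and comes back at 17 without a new compound: the face is fixed by a catalyst instead of by the ring, using Shi epoxidation with the fructose-derived ketone antipode matched to the (1R,10R) epoxide (KHSO5, K2CO3 buffer, MeCN–dimethoxymethane–water, 0 °C).

**Further compounds**
F1 | step 10 | methyl (6E,9S,10E)-9-hydroxy-12,12-dimethoxy-6,10-dimethyldodeca-6,10-dien-2-ynoate | COC(OC)/C=C(C)/[C@@H](O)C/C=C(\C)CCC#CC(=O)OC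
F2 | step 10 | methyl (2Z,6E,9S,10E)-9-hydroxy-2-(hydroxymethyl)-3-iodo-12,12-dimethoxy-6,10-dimethyldodeca-2,6,10-trienoate | COC(OC)/C=C(C)/[C@@H](O)C/C=C(\C)CC/C(I)=C(\CO)C(=O)OC
F3 | step 10 | methyl (2Z,6E,9S,10E)-9-hydroxy-2-(hydroxymethyl)-3-iodo-6,10-dimethyl-12-oxododeca-2,6,10-trienoate | O=C/C=C(C)/[C@@H](O)C/C=C(\C)CC/C(I)=C(\CO)C(=O)OC
F4 | step 10 | (6E,9S,10E,11aR)-9-hydroxy-3-(hydroxymethyl)-6,10-dimethyl-4,5,8,9-tetrahydrocyclodeca[b]furan-2(11aH)-one | OCC1=C2CC/C(C)=C/C[C@H](O)/C(C)=C/[C@H]2OC1=O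
F5 | step 9 | (1S,2E,4S,8E)-5-ethenylidene-4-hydroxy-2,8-dimethylcyclodeca-2,8-dien-1-yl acetate | C=C=C1CC/C(C)=C/C[C@H](OC(C)=O)/C(C)=C/[C@@H]1O
F6 | step 9 | (1S,2E,4R,8E)-4-(2-chloroacetoxy)-5-ethenylidene-2,8-dimethylcyclodeca-2,8-dien-1-yl acetate | C=C=C1CC/C(C)=C/C[C@H](OC(C)=O)/C(C)=C/[C@H]1OC(=O)CCl
F0 | step 11 | none | none
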